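**Plan**

- Retrosynthesis: the quinone is taken back to its 1,4-dimethoxynaphthalene. The side chain (C1 at the ring to C32) is then cut at the C15–C16 single bond, between the methyl-bearing sp2 carbon C15 and the methylene C16. This gives a C30 (E)-alkenyl iodide and a C21 primary alkyl radical, made from a C22 acid by loss of CO2.
- The C30 half is cut at C12–C13 and C15–CH3 (propargyl dianion, MeI), at C1–C2 and C3–CH3 (benzylic coupling, carboalumination) and at C4–C5 (propargyl dianion), back to (S)-citronellyl bromide. The C22 acid is cut at C16–C17, back to geranylgeraniol and ethyl acetate.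
- Forward: no ring is made; both rings of the naphthalene are bought. The chain grows from the citronellyl core toward the ring (C4–C5, then C1–C3), then outward (C12–C16). The halves are joined at C15–C16 and the quinone level is restored last.
- Stereochemistry: 7R comes unchanged from (S)-citronellyl bromide; 18E, 22E, 26E from geranylgeraniol; 10E from E-selective SeO2 oxidation; 2E from syn-carboalumination; 14E from syn-hydrozirconation, kept by the stereoretentive coupling.
- Enabling feature: C16 is a primary sp3 carbon homoallylic to C18=C19, so its radical is not allylic and has no alkene placed for 5- or 6-membered ring closure; C15 is an sp2 carbon that can carry iodine. The quinone ring is held as the dimethyl ether because a free quinone would be reduced at the cathode and would trap the radical.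

Key step: step 12

Remark: all-E geranylgeraniol, (S)-citronellyl bromide and 1,4-dimethoxy-2-methylnaphthalene are taken as purchasable; the enantiomeric purity of the target is then that of the citronellyl bromide.

**Route**

Step 1
Reactants: 1 (2E,6E,10E)-geranylgeraniol
Product: 2 (2E,6E,10E)-geranylgeranyl bromide
Conditions: PBr3 (0.4 equiv), Et2O, 0 °C, dark
Reagents that add atoms: phosphorus tribromide, BrP(Br)Br
Why: Bromination of a primary allylic alcohol through its bromophosphite by SN2 displacement at 0 °C should keep the 2E geometry and avoid allylic transposition.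

Step 2
Reactants: 2 (2E,6E,10E)-geranylgeranyl bromide
Product: 3 ethyl (4E,8E,12E)-5,9,13,17-tetramethyloctadeca-4,8,12,16-tetraenoate
Conditions: EtOAc (3 equiv), LiN(i-Pr)2 (3 equiv), THF, −78 °C; then 2, DMPU, −78 to −40 °C
Reagents that add atoms: ethyl acetate (as its lithium enolate), CCOC(C)=O
Why: Enolate alkylation by SN2 attack on a primary allylic bromide, with excess enolate at low temperature, should suppress double alkylation and SN2' attack and leave the E double bonds untouched.

Step 3
Reactants: 3 ethyl (4E,8E,12E)-5,9,13,17-tetramethyloctadeca-4,8,12,16-tetraenoate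
Product: 4 (4E,8E,12E)-5,9,13,17-tetramethyloctadeca-4,8,12,16-tetraenoic acid
Conditions: LiOH, THF/MeOH/H2O, rt; then dilute aq. HCl
Reagents that add atoms: lithium hydroxide, [Li+].[OH-]
Why: Saponification of an unhindered ester; no alkene is conjugated to the carboxyl, so no isomerisation is expected.

Step 4
Reactants: 4 (4E,8E,12E)-5,9,13,17-tetramethyloctadeca-4,8,12,16-tetraenoic acid
Product: 5 1,3-dioxoisoindolin-2-yl (4E,8E,12E)-5,9,13,17-tetramethyloctadeca-4,8,12,16-tetraenoate
Conditions: N-hydroxyphthalimide, N,N'-diisopropylcarbodiimide, DMAP (cat.), CH2Cl2, rt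
Reagents that add atoms: N-hydroxyphthalimide, O=C1c2ccccc2C(=O)N1O
Why: Steglich-type carbodiimide esterification under neutral conditions should give the redox-active N-acyloxyphthalimide without touching the polyene.

Step 5
Reactants: 6 (S)-citronellyl bromide
Product: 7 (2E,6S)-8-bromo-2,6-dimethyloct-2-en-1-ol
Conditions: SeO2 (0.3 equiv), t-BuOOH (70% aq., 3 equiv), salicylic acid (0.1 equiv), CH2Cl2, rt
Reagents that add atoms: selenium dioxide, O=[Se]=O; tert-butyl hydroperoxide, CC(C)(C)OO
Why: Catalytic SeO2 allylic oxidation (ene reaction, then [2,3]-sigmatropic shift) should hydroxylate the methyl group trans to the chain on the only alkene, giving the E allylic alcohol and leaving the primary bromide and the stereocentre untouched.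

Step 6
Reactants: 7 (2E,6S)-8-bromo-2,6-dimethyloct-2-en-1-ol
Product: 8 (2E,6R)-2,6-dimethylundec-2-en-10-yn-1-ol
Conditions: n-BuLi (1.0 equiv), THF, −78 °C; then 1,3-dilithiopropyne (from propyne, n-BuLi, TMEDA, Et2O/hexane), −78 °C to rt; H2O
Reagents that add atoms: 1,3-dilithiopropyne (from propyne, CC#C), [Li]CC#C[Li]
Why: After the alcohol is masked as its lithium alkoxide, the propargyl dianion should alkylate the primary bromide at its sp3 carbon (SN2) and the acetylide is protonated on work-up; the stereocentre is not at the reacting carbon and its descriptor changes only by priority.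

Step 7
Reactants: 9 1,4-dimethoxy-2-methylnaphthalene
Product: 10 2-(chloromethyl)-1,4-dimethoxy-3-methylnaphthalene
Conditions: (CH2O)n, conc. aq. HCl, AcOH, rt
Reagents that add atoms: formaldehyde (as paraformaldehyde), C=O; hydrogen chloride, Cl
Why: Blanc chloromethylation should occur at C3, the only free position of the dimethoxylated ring and the most electron-rich site.

Step 8
Reactants: 8 (2E,6R)-2,6-dimethylundec-2-en-10-yn-1-ol; 10 2-(chloromethyl)-1,4-dimethoxy-3-methylnaphthalene
Product: 12 (2E,6R,10E)-12-(1,4-dimethoxy-3-methylnaphthalen-2-yl)-2,6,10-trimethyldodeca-2,10-dien-1-ol, via alkenyldimethylalane 11 (not isolated)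
Conditions: Me3Al (3.5 equiv), Cp2ZrCl2 (0.25 equiv), ClCH2CH2Cl, 0 °C to rt; then 10, Ni(PPh3)2Cl2 (5 mol %) pre-reduced with n-BuLi (10 mol %), THF, rt; dilute aq. HCl
Reagents that add atoms: trimethylaluminium, C[Al](C)C
Why: Zirconium-catalysed syn-methylalumination of the terminal alkyne puts methyl on the inner carbon and aluminium on the terminal carbon, cis to each other, which sets the 10E alkene; the alkenylalane then couples with the benzylic chloride under zerovalent-nickel catalysis with retention, while the alcohol rides as its dimethylaluminium alkoxide and the trisubstituted alkene is inert.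

Step 9
Reactants: 12 (2E,6R,10E)-12-(1,4-dimethoxy-3-methylnaphthalen-2-yl)-2,6,10-trimethyldodeca-2,10-dien-1-ol
Product: 13 2-[(2E,7R,10E)-12-bromo-3,7,11-trimethyldodeca-2,10-dien-1-yl]-1,4-dimethoxy-3-methylnaphthalene
Conditions: CBr4, PPh3, CH2Cl2, 0 °C
Reagents that add atoms: carbon tetrabromide, BrC(Br)(Br)Br
Why: Appel bromination under neutral conditions proceeds by SN2 at the primary allylic carbon, so the E geometry should be kept and the aryl ethers and alkenes untouched.

Step 10
Reactants: 13 2-[(2E,7R,10E)-12-bromo-3,7,11-trimethyldodeca-2,10-dien-1-yl]-1,4-dimethoxy-3-methylnaphthalene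
Product: 15 2-[(2E,7R,10E)-3,7,11-trimethylhexadeca-2,10-dien-14-yn-1-yl]-1,4-dimethoxy-3-methylnaphthalene, via lithium acetylide 14 (not isolated)
Conditions: 1,3-dilithiopropyne (1.2 equiv; from propyne, n-BuLi, TMEDA), THF, −78 °C; then MeI (excess), −78 °C to rt
Reagents that add atoms: 1,3-dilithiopropyne (from propyne, CC#C), [Li]CC#C[Li]; iodomethane, CI
Why: Sequential alkylation of the propargyl dianion: its sp3 carbanion should displace the allylic bromide by SN2 at −78 °C, and the lithium acetylide that remains is methylated by MeI to give the 2-alkyne.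

Step 11
Reactants: 15 2-[(2E,7R,10E)-3,7,11-trimethylhexadeca-2,10-dien-14-yn-1-yl]-1,4-dimethoxy-3-methylnaphthalene
Product: 17 2-[(2E,7R,10E,14E)-15-iodo-3,7,11-trimethylhexadeca-2,10,14-trien-1-yl]-1,4-dimethoxy-3-methylnaphthalene, via alkenylzirconocene chloride 16 (not isolated)
Conditions: Cp2Zr(H)Cl (2.5 equiv), THF, 50 °C; then I2, THF, 0 °C
Reagents that add atoms: iodine, II
Why: Syn-hydrozirconation with excess Cp2Zr(H)Cl under equilibrating conditions should place zirconium on the less hindered, methyl-bearing alkyne carbon, and iodinolysis with retention then gives the 14E iodide (iodine trans to the chain); the trisubstituted alkenes should not react.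

Step 12
Reactants: 5 1,3-dioxoisoindolin-2-yl (4E,8E,12E)-5,9,13,17-tetramethyloctadeca-4,8,12,16-tetraenoate; 17 2-[(2E,7R,10E,14E)-15-iodo-3,7,11-trimethylhexadeca-2,10,14-trien-1-yl]-1,4-dimethoxy-3-methylnaphthalene
Product: 18 2-[(2E,7R,10E,14E,18E,22E,26E)-3,7,11,15,19,23,27,31-octamethyldotriaconta-2,10,14,18,22,26,30-heptaen-1-yl]-1,4-dimethoxy-3-methylnaphthalene
Conditions: 5 (1.5 equiv), NiCl2·6H2O (20 mol %), 2,2'-bipyridine (20 mol %), AgNO3 (0.3 equiv, deposits silver nanoparticles on the cathode), LiCl, DMF/THF, Mg anode, reticulated vitreous carbon cathode, undivided cell, constant current (about 2.5 F/mol), rt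
Reagents that add atoms: none
Why: At the silver-coated cathode the bipyridine nickel catalyst is reduced to low-valent nickel, which adds to the C–I bond of 17 with retention to give an (E)-alkenyl divalent-nickel species, while electron transfer to 5 releases phthalimide anion and CO2 and leaves the primary C16 radical; radical capture gives an alkyl(alkenyl) trivalent-nickel complex, and reductive elimination forms the C15–C16 bond, the magnesium anode supplying the electrons. The closest known reaction type is the nickel-electrocatalytic decarboxylative alkenylation of redox-active esters with alkenyl iodides used to assemble polyene terpenoids. No ring is closed and no stereocentre is made; the 14E geometry is fixed in 17 by the syn-hydrozirconation and is kept because neither oxidative addition nor reductive elimination inverts the alkenyl carbon. The step needs cross- over homo-coupling, retention of all E double bonds and no radical side reaction: the radical is primary and homoallylic to C18=C19, so it is not allylic and can only close a reversible 3-exo ring, and capture by nickel should outrun hydrogen abstraction. The naphthoquinone is carried as its 1,4-dimethyl ether because the free quinone would be reduced at the cathode before nickel and would add the alkyl radical; the excess of 5 makes up for radical dimerisation.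

Step 13
Reactants: 18 2-[(2E,7R,10E,14E,18E,22E,26E)-3,7,11,15,19,23,27,31-octamethyldotriaconta-2,10,14,18,22,26,30-heptaen-1-yl]-1,4-dimethoxy-3-methylnaphthalene
Product: 19 2-methyl-3-[(2E,7R,10E,14E,18E,22E,26E)-3,7,11,15,19,23,27,31-octamethyldotriaconta-2,10,14,18,22,26,30-heptaen-1-yl]naphthalene-1,4-dione
Conditions: (NH4)2Ce(NO3)6 (2.5 equiv), MeCN/CH2Cl2/H2O, 0 °C, short reaction time
Reagents that add atoms: water, O
Why: Oxidative demethylation by (NH4)2Ce(NO3)6 goes through the arene radical cation and addition of water with loss of methanol, and the dimethoxynaphthalene is far easier to oxidise than the isolated alkenes, so the chain and the remote stereocentre should survive.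

**Compound list**

1 | (2E,6E,10E)-geranylgeraniol, (2E,6E,10E)-3,7,11,15-tetramethylhexadeca-2,6,10,14-tetraen-1-ol | CC(C)=CCC/C(C)=C/CC/C(C)=C/CC/C(C)=C/CO | starting material
2 | (2E,6E,10E)-geranylgeranyl bromide, (2E,6E,10E)-1-bromo-3,7,11,15-tetramethylhexadeca-2,6,10,14-tetraene | CC(C)=CCC/C(C)=C/CC/C(C)=C/CC/C(C)=C/CBr | intermediate
3 | ethyl (4E,8E,12E)-5,9,13,17-tetramethyloctadeca-4,8,12,16-tetraenoate | CC(C)=CCC/C(C)=C/CC/C(C)=C/CC/C(C)=C/CCC(=O)OCC | intermediate
4 | (4E,8E,12E)-5,9,13,17-tetramethyloctadeca-4,8,12,16-tetraenoic acid | CC(C)=CCC/C(C)=C/CC/C(C)=C/CC/C(C)=C/CCC(=O)O | intermediate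
5 | 1,3-dioxoisoindolin-2-yl (4E,8E,12E)-5,9,13,17-tetramethyloctadeca-4,8,12,16-tetraenoate (N-acyloxyphthalimide) | CC(C)=CCC/C(C)=C/CC/C(C)=C/CC/C(C)=C/CCC(=O)ON1C(=O)c2ccccc2C1=O | intermediate
6 | (S)-citronellyl bromide, (6S)-8-bromo-2,6-dimethyloct-2-ene | CC(C)=CCC[C@H](C)CCBr | starting material
7 | (2E,6S)-8-bromo-2,6-dimethyloct-2-en-1-ol | OC/C(C)=C/CC[C@H](C)CCBr | intermediate
8 | (2E,6R)-2,6-dimethylundec-2-en-10-yn-1-ol | OC/C(C)=C/CC[C@H](C)CCCC#C | intermediate
9 | 1,4-dimethoxy-2-methylnaphthalene | COc1cc(C)c(OC)c2ccccc12 | starting material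
10 | 2-(chloromethyl)-1,4-dimethoxy-3-methylnaphthalene | ClCc1c(C)c(OC)c2ccccc2c1OC | intermediate
11 | alkenyldimethylalane: (2E,6R,10E)-11-(dimethylalumanyl)-2,6,10-trimethylundeca-2,10-dien-1-ol as its dimethylaluminium alkoxide, aluminium trans to the chain | C[Al](C)OC/C(C)=C/CC[C@H](C)CCC/C(C)=C/[Al](C)C | intermediate
12 | (2E,6R,10E)-12-(1,4-dimethoxy-3-methylnaphthalen-2-yl)-2,6,10-trimethyldodeca-2,10-dien-1-ol | OC/C(C)=C/CC[C@H](C)CCC/C(C)=C/Cc1c(C)c(OC)c2ccccc2c1OC | intermediate
13 | 2-[(2E,7R,10E)-12-bromo-3,7,11-trimethyldodeca-2,10-dien-1-yl]-1,4-dimethoxy-3-methylnaphthalene | BrC/C(C)=C/CC[C@H](C)CCC/C(C)=C/Cc1c(C)c(OC)c2ccccc2c1OC | intermediate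
14 | lithium acetylide of 2-[(2E,7R,10E)-3,7,11-trimethylpentadeca-2,10-dien-14-yn-1-yl]-1,4-dimethoxy-3-methylnaphthalene | [Li]C#CCC/C(C)=C/CC[C@H](C)CCC/C(C)=C/Cc1c(C)c(OC)c2ccccc2c1OC | intermediate
15 | 2-[(2E,7R,10E)-3,7,11-trimethylhexadeca-2,10-dien-14-yn-1-yl]-1,4-dimethoxy-3-methylnaphthalene | CC#CCC/C(C)=C/CC[C@H](C)CCC/C(C)=C/Cc1c(C)c(OC)c2ccccc2c1OC | intermediate
16 | alkenylzirconocene chloride: Cp2Zr(Cl) on C15 of the chain of 15, hydrogen on C14, zirconium trans to the chain | Cl[Zr](C1C=CC=C1)(C1C=CC=C1)/C(C)=C/CC/C(C)=C/CC[C@H](C)CCC/C(C)=C/Cc1c(C)c(OC)c2ccccc2c1OC | intermediate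
17 | 2-[(2E,7R,10E,14E)-15-iodo-3,7,11-trimethylhexadeca-2,10,14-trien-1-yl]-1,4-dimethoxy-3-methylnaphthalene | I/C(C)=C/CC/C(C)=C/CC[C@H](C)CCC/C(C)=C/Cc1c(C)c(OC)c2ccccc2c1OC | intermediate
18 | 2-[(2E,7R,10E,14E,18E,22E,26E)-3,7,11,15,19,23,27,31-octamethyldotriaconta-2,10,14,18,22,26,30-heptaen-1-yl]-1,4-dimethoxy-3-methylnaphthalene | CC(C)=CCC/C(C)=C/CC/C(C)=C/CC/C(C)=C/CC/C(C)=C/CC/C(C)=C/CC[C@H](C)CCC/C(C)=C/Cc1c(C)c(OC)c2ccccc2c1OC | intermediate
19 | 2-methyl-3-[(2E,7R,10E,14E,18E,22E,26E)-3,7,11,15,19,23,27,31-octamethyldotriaconta-2,10,14,18,22,26,30-heptaen-1-yl]naphthalene-1,4-dione (CNP0107344.1) | CC(C)=CCC/C(C)=C/CC/C(C)=C/CC/C(C)=C/CC/C(C)=C/CC/C(C)=C/CC[C@H](C)CCC/C(C)=C/CC1=C(C)C(=O)c2ccccc2C1=O | target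

**Count and risks**

Total step count: 13. Longest linear sequence: 8 steps (steps 5, 6, 8, 9, 10, 11, 12, 13, from (S)-citronellyl bromide).

Steps most likely to fail:

1. Step 12. The alkyl radical may be lost to dimerisation or hydrogen-atom capture before nickel traps it, and oxidative addition at the α-methyl alkenyl iodide may be slow, so that the iodide is reduced instead of coupled. The fallback is a two-electron B-alkyl Suzuki–Miyaura coupling; it sets out from 1, with 17 as partner, and comes back at 18. Oxidation of 1 with MnO2 (hexane, rt) should give (2E,6E,10E)-geranylgeranial F1. Wittig methylenation (Ph3P=CH2 from Ph3PCH3Br and n-BuLi, THF, 0 °C) should give (3E,7E,11E)-4,8,12,16-tetramethylheptadeca-1,3,7,11,15-pentaene F2. 9-BBN (THF, 0 °C to rt) should add only to the monosubstituted terminal double bond, boron on C1, to give 9-[(3E,7E,11E)-4,8,12,16-tetramethylheptadeca-3,7,11,15-tetraen-1-yl]-9-borabicyclo[3.3.1]nonane F3. F3 is coupled without isolation with 17 [Pd(dppf)Cl2, AsPh3, Cs2CO3, DMF/THF/H2O, rt], with retention at the alkenyl carbon, to give 18.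

2. Step 11. Zirconium may be delivered partly to the inner alkyne carbon, which would give a regioisomeric iodide that is hard to remove. The fallback avoids hydrometalation: the large alkyl group and the methyl group are put one after the other on a 1,1-dibromoalkene. It sets out from 13 and comes back at 18, passing by 15 to 17 and step 12. Alkylation of 13 with the lithium enolate of ethyl acetate (as in step 2) should give ethyl (4E,8R,12E)-14-(1,4-dimethoxy-3-methylnaphthalen-2-yl)-4,8,12-trimethyltetradeca-4,12-dienoate F4. i-Bu2AlH (CH2Cl2, −78 °C) should give the aldehyde (4E,8R,12E)-14-(1,4-dimethoxy-3-methylnaphthalen-2-yl)-4,8,12-trimethyltetradeca-4,12-dienal F5. Corey–Fuchs dibromo-olefination (CBr4, PPh3, CH2Cl2, 0 °C) should give 2-[(2E,7R,10E)-15,15-dibromo-3,7,11-trimethylpentadeca-2,10,14-trien-1-yl]-1,4-dimethoxy-3-methylnaphthalene F6. Palladium-catalysed mono-coupling with the borane F3 of the first fallback [Pd2(dba)3, tri(2-furyl)phosphine, aq. K3PO4, THF] should take place at the more accessible bromine trans to the chain and give 2-[(2E,7R,10E,14Z,18E,22E,26E)-15-bromo-3,7,11,19,23,27,31-heptamethyldotriaconta-2,10,14,18,22,26,30-heptaen-1-yl]-1,4-dimethoxy-3-methylnaphthalene F7. Methylation with retention (Me2Zn, Pd(t-Bu3P)2, THF) then gives 18.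

3. Step 8. Carboalumination may stall on the alkoxide-bearing substrate, or the alkenylalane may be protonated or couple sluggishly with the benzylic chloride in the presence of the aluminium alkoxide. The fallback reverses the polarity of the coupling; it sets out from 8 and 10 and comes back at 12. The alane 11, made as in step 8, is quenched with I2 (THF, −30 °C) to give (2E,6R,10E)-11-iodo-2,6,10-trimethylundeca-2,10-dien-1-ol F8. Zinc dust (LiCl, THF, rt) inserts into 10 to give [(1,4-dimethoxy-3-methylnaphthalen-2-yl)methyl]zinc chloride F9. Negishi coupling of F8 with excess F9 (Pd(PPh3)4, THF, rt) gives 12.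

**Further compounds**

F1 | step 12 | (2E,6E,10E)-geranylgeranial, (2E,6E,10E)-3,7,11,15-tetramethylhexadeca-2,6,10,14-tetraenal | CC(C)=CCC/C(C)=C/CC/C(C)=C/CC/C(C)=C/C=O
F2 | step 12 | (3E,7E,11E)-4,8,12,16-tetramethylheptadeca-1,3,7,11,15-pentaene | CC(C)=CCC/C(C)=C/CC/C(C)=C/CC/C(C)=C/C=C
F3 | step 12 | 9-[(3E,7E,11E)-4,8,12,16-tetramethylheptadeca-3,7,11,15-tetraen-1-yl]-9-borabicyclo[3.3.1]nonane | CC(C)=CCC/C(C)=C/CC/C(C)=C/CC/C(C)=C/CCB1C2CCCC1CCC2
F4 | step 11 | ethyl (4E,8R,12E)-14-(1,4-dimethoxy-3-methylnaphthalen-2-yl)-4,8,12-trimethyltetradeca-4,12-dienoate | CCOC(=O)CC/C(C)=C/CC[C@H](C)CCC/C(C)=C/Cc1c(C)c(OC)c2ccccc2c1OC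
F5 | step 11 | (4E,8R,12E)-14-(1,4-dimethoxy-3-methylnaphthalen-2-yl)-4,8,12-trimethyltetradeca-4,12-dienal | O=CCC/C(C)=C/CC[C@H](C)CCC/C(C)=C/Cc1c(C)c(OC)c2ccccc2c1OC
F6 | step 11 | 2-[(2E,7R,10E)-15,15-dibromo-3,7,11-trimethylpentadeca-2,10,14-trien-1-yl]-1,4-dimethoxy-3-methylnaphthalene | BrC(Br)=CCC/C(C)=C/CC[C@H](C)CCC/C(C)=C/Cc1c(C)c(OC)c2ccccc2c1OC
F7 | step 11 | 2-[(2E,7R,10E,14Z,18E,22E,26E)-15-bromo-3,7,11,19,23,27,31-heptamethyldotriaconta-2,10,14,18,22,26,30-heptaen-1-yl]-1,4-dimethoxy-3-methylnaphthalene | CC(C)=CCC/C(C)=C/CC/C(C)=C/CC/C(C)=C/CC/C(Br)=C/CC/C(C)=C/CC[C@H](C)CCC/C(C)=C/Cc1c(C)c(OC)c2ccccc2c1OC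
F8 | step 8 | (2E,6R,10E)-11-iodo-2,6,10-trimethylundeca-2,10-dien-1-ol | OC/C(C)=C/CC[C@H](C)CCC/C(C)=C/I
F9 | step 8 | [(1,4-dimethoxy-3-methylnaphthalen-2-yl)methyl]zinc chloride | Cl[Zn]Cc1c(C)c(OC)c2ccccc2c1OC
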